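**Retrosynthetic overview**
1. Only one ring is built, the quinone ring, and it is built last: Dieckmann closure (side-chain carbanion onto the ortho ester carbonyl, C3–C4) of an o-(methoxycarbonyl)phenyl 1,2-diketone that already carries the complete, unprotected side chain. This is the oxidised counterpart of the o-succinylbenzoate → naphthoate closure.
2. That diketo ester is released in the flask from isochroman-1,4-dione and the full side-chain aldehyde (Knoevenagel, then methoxide).
3. Side-chain aldehyde ⇒ cross-metathesis (E-enoate) of a methacrylate aldehyde with (R)-3-methylidenehept-6-en-2-ol.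
4. Stereocentre ⇒ bought as (R)-but-3-yn-2-ol and carried through a Cu-catalysed carbomagnesiation; no protecting groups.
5. Ring order: benzene ring bought (2-acetylbenzoic acid) → temporary lactone ring (isochromandione) → quinone ring (final step).

Assumption: the quinone ring of the rhinacanthins is taken to arise in the plant as in lawsone, by the o-succinylbenzoate pathway; 1, 2, 5, 6 and 11 are taken as catalogue items.

**Step 1**
Reactants: 1 (R)-but-3-yn-2-ol; 2 but-3-enylmagnesium bromide
Product: 4 (2R)-3-methylidenehept-6-en-2-ol, via alkenylmagnesium chelate 3 (not isolated)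
Conditions: 2 (3 equiv), CuI (10 mol%), THF/Et2O, −10 °C → rt, 16 h; then H2O
Reagents that add atoms: none
Why: Cu-catalysed anti-carbomagnesiation of a propargylic alkoxide (Duboudin-type) puts the alkyl group on the internal alkyne carbon and Mg on the terminus as a five-membered chelate, which water protonates to the 1,1-disubstituted alkene; the (R) centre comes from 1 and is not involved.

**Step 2**
Reactants: 5 2,2-dimethylpent-4-en-1-ol; 6 methacryloyl chloride
Product: 7 2,2-dimethylpent-4-en-1-yl methacrylate
Conditions: Et3N, DMAP (5 mol%), BHT (trace), CH2Cl2, 0 °C → rt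
Reagents that add atoms: none
Why: DMAP-catalysed acylation (nucleophilic acyl substitution) of a primary alcohol by an acid chloride.

**Step 3**
Reactants: 7 2,2-dimethylpent-4-en-1-yl methacrylate
Product: 9 2,2-dimethyl-4-oxobutyl methacrylate, via secondary ozonide 8 (not isolated)
Conditions: O3 (about 0.95 equiv, Sudan Red 7B end-point), CH2Cl2, −78 °C; then Me2S, −78 °C → rt
Reagents that add atoms: ozone, [O-][O+]=O
Why: Criegee ozonolysis is electrophilic, so with limiting ozone at −78 °C the isolated monosubstituted alkene is attacked ahead of the conjugated, electron-poor methacrylate, and Me2S reduces ozonide 8 to the aldehyde.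

**Step 4**
Reactants: 4 (2R)-3-methylidenehept-6-en-2-ol; 9 2,2-dimethyl-4-oxobutyl methacrylate
Product: 10 2,2-dimethyl-4-oxobutyl (2E,7R)-7-hydroxy-2-methyl-6-methylideneoct-2-enoate
Conditions: Hoveyda–Grubbs II (5 mol%), 9 (3 equiv, excess recovered), 1,4-benzoquinone (10 mol%), CH2Cl2, 40 °C
Reagents that add atoms: none
Why: Olefin cross-metathesis of a type I terminal alkene with a type III methacrylate gives the trisubstituted enoate with E geometry under thermodynamic control, while the hindered 1,1-disubstituted carbinol alkene of 4, the aldehyde and the free OH are spectators; the stereocentre is not touched.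

**Step 5**
Reactants: 11 2-acetylbenzoic acid
Product: 13 isochroman-1,4-dione, via 2-(bromoacetyl)benzoic acid 12 (not isolated)
Conditions: Br2 (1.05 equiv), AcOH, cat. HBr, 25–40 °C; then H2O, reflux
Reagents that add atoms: none
Why: Acid-catalysed α-bromination of the methyl ketone through its enol, then intramolecular O-alkylation by the carboxylate (6-exo-tet lactonisation) in hot water, gives the keto lactone.

**Step 6**
Reactants: 10 2,2-dimethyl-4-oxobutyl (2E,7R)-7-hydroxy-2-methyl-6-methylideneoct-2-enoate; 13 isochroman-1,4-dione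
Product: 16 rhinacanthin I, via alkylidene isochromandione 14 (not isolated), via diketo ester 15 (not isolated)
Conditions: morpholine/AcOH (10 mol% each), toluene, 4 Å MS, 40 °C; then NaOMe (1.2 equiv), MeOH, 0 °C, 30 min; cold 1 M HCl
Reagents that add atoms: none
Why: Knoevenagel condensation at the acidic C3 of 13 gives enol lactone 14, methoxide opens it to the o-(methoxycarbonyl)aryl 1,2-diketone enolate 15, and Dieckmann (Claisen) attack of its α-carbon on the ester (the bond closed in the o-succinylbenzoate pathway) expels methoxide and gives the 2-hydroxy-1,4-quinone directly as its inert enolate, so the hindered α-methyl enoate ester meets only about one equivalent of transient methoxide at 0 °C; the (R) carbinol is not involved.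

**Compound list**
1 | (R)-but-3-yn-2-ol | C[C@@H](O)C#C | starting material
2 | but-3-enylmagnesium bromide (THF solution) | C=CCC[Mg]Br | starting material
3 | (5R)-4-(but-3-enyl)-5-methyl-2,5-dihydro-1,2-oxamagnesole (cyclic alkenylmagnesium alkoxide) | C[C@H]1O[Mg]C=C1CCC=C | intermediate (not isolated)
4 | (2R)-3-methylidenehept-6-en-2-ol | C[C@@H](O)C(=C)CCC=C | intermediate
5 | 2,2-dimethylpent-4-en-1-ol | C=CCC(C)(C)CO | starting material
6 | methacryloyl chloride | C=C(C)C(=O)Cl | starting material
7 | 2,2-dimethylpent-4-en-1-yl methacrylate | C=CCC(C)(C)COC(=O)C(C)=C | intermediate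
8 | 2,2-dimethyl-3-(1,2,4-trioxolan-3-yl)propyl methacrylate (secondary ozonide, racemic) | C=C(C)C(=O)OCC(C)(C)CC1OCOO1 | intermediate (not isolated)
9 | 2,2-dimethyl-4-oxobutyl methacrylate | C=C(C)C(=O)OCC(C)(C)CC=O | intermediate
10 | 2,2-dimethyl-4-oxobutyl (2E,7R)-7-hydroxy-2-methyl-6-methylideneoct-2-enoate | C=C(CC/C=C(\C)C(=O)OCC(C)(C)CC=O)[C@@H](C)O | intermediate
11 | 2-acetylbenzoic acid | CC(=O)c1ccccc1C(=O)O | starting material
12 | 2-(bromoacetyl)benzoic acid | O=C(CBr)c1ccccc1C(=O)O | intermediate (not isolated)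
13 | isochroman-1,4-dione (1H-isochromene-1,4(3H)-dione) | O=C1COC(=O)c2ccccc12 | intermediate
14 | 2,2-dimethyl-4-[(3Z)-1,4-dioxoisochroman-3-ylidene]butyl (2E,7R)-7-hydroxy-2-methyl-6-methylideneoct-2-enoate (Z assumed; the geometry is lost in 15) | C=C(CC/C=C(\C)C(=O)OCC(C)(C)C/C=C1\OC(=O)c2ccccc2C1=O)[C@@H](C)O | intermediate (not isolated)
15 | methyl 2-(6-{[(2E,7R)-7-hydroxy-2-methyl-6-methylideneoct-2-enoyl]oxy}-5,5-dimethyl-2-oxohexanoyl)benzoate (present as its enolate) | C=C(CC/C=C(\C)C(=O)OCC(C)(C)CCC(=O)C(=O)c1ccccc1C(=O)OC)[C@@H](C)O | intermediate (not isolated)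
16 | rhinacanthin I, 3-(3-hydroxy-1,4-dioxo-1,4-dihydronaphthalen-2-yl)-2,2-dimethylpropyl (2E,7R)-7-hydroxy-2-methyl-6-methylideneoct-2-enoate | C=C(CC/C=C(\C)C(=O)OCC(C)(C)CC1=C(O)C(=O)c2ccccc2C1=O)[C@@H](C)O | target

**Totals**
Total steps: 6. Longest linear sequence: 4 (steps 2, 3, 4, 6).

**Three steps most likely to fail**

Step 6. Risks are methanolysis of the side-chain ester, and a second isochromandione adding to 14 (a reversible Michael bis-adduct). The fallback closes the ring before any ester exists and finishes the chain afterwards; it sets out from 5 and comes back at 16. Ozonolysis of 5 (O3, CH2Cl2/MeOH, −78 °C; Me2S) gives 4,4-dimethyloxolan-2-ol F1, the lactol of 4-hydroxy-3,3-dimethylbutanal. F1 and 13 under the step 6 conditions (NaOMe can now be used in excess at rt; any tetrahydrofuranyl oxa-Michael adduct reverts under the base) give 2-hydroxy-3-(3-hydroxy-2,2-dimethylpropyl)naphthalene-1,4-dione F2. Acylation of the primary OH with 6 (Et3N, DMAP, CH2Cl2, 0 °C; a NaHCO3 wash cleaves any quinone enol ester) gives 3-(3-hydroxy-1,4-dioxo-1,4-dihydronaphthalen-2-yl)-2,2-dimethylpropyl methacrylate F3. Cross-metathesis of F3 with 4 under the step 4 conditions gives 16.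

Step 3. The risk is that ozone also cleaves the methacrylate, whose rate is only about an order of magnitude lower. The fallback replaces ozone by a peracid that does not touch electron-poor alkenes; it sets out from 7 and comes back at 9. Epoxidation of 7 with mCPBA (CH2Cl2, rt) gives 2,2-dimethyl-3-(oxiran-2-yl)propyl methacrylate F4, and periodic acid (H5IO6, THF/H2O, rt) cleaves F4 to 9.

Step 4. Risks are slow metathesis of the methacrylate, homodimer of 4, and Ru-hydride isomerisation of the allylic alcohol. The fallback makes the enoate by Horner–Wadsworth–Emmons olefination after the ring is closed; it sets out from 5 and 1, uses 13, and comes back at 16. Esterification of 5 with commercial 2-(diethoxyphosphoryl)propanoic acid (DCC, DMAP) gives 2,2-dimethylpent-4-en-1-yl 2-(diethoxyphosphoryl)propanoate F5. Ozonolysis of F5 (no competing alkene; Me2S) gives 2,2-dimethyl-4-oxobutyl 2-(diethoxyphosphoryl)propanoate F6. F6 and 13 under the step 6 conditions give 3-(3-hydroxy-1,4-dioxo-1,4-dihydronaphthalen-2-yl)-2,2-dimethylpropyl 2-(diethoxyphosphoryl)propanoate F7. Separately, 1 is carbomagnesiated as in step 1 with commercial [2-(1,3-dioxolan-2-yl)ethyl]magnesium bromide to give (2R)-5-(1,3-dioxolan-2-yl)-3-methylidenepentan-2-ol F8. Aqueous AcOH hydrolyses F8 to (6R)-6-methyl-5-methylideneoxan-2-ol F9, the lactol of the hydroxy aldehyde. Olefination of F9 with F7 (LiCl, DBU, MeCN, one extra equivalent of base for the quinone OH) gives the E-enoate 16.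

**Further compounds**
F1 | step 6 | 4,4-dimethyloxolan-2-ol | CC1(C)COC(O)C1
F2 | step 6 | 2-hydroxy-3-(3-hydroxy-2,2-dimethylpropyl)naphthalene-1,4-dione | CC(C)(CO)CC1=C(O)C(=O)c2ccccc2C1=O
F3 | step 6 | 3-(3-hydroxy-1,4-dioxo-1,4-dihydronaphthalen-2-yl)-2,2-dimethylpropyl methacrylate | C=C(C)C(=O)OCC(C)(C)CC1=C(O)C(=O)c2ccccc2C1=O
F4 | step 3 | 2,2-dimethyl-3-(oxiran-2-yl)propyl methacrylate (racemic) | C=C(C)C(=O)OCC(C)(C)CC1CO1
F5 | step 4 | 2,2-dimethylpent-4-en-1-yl 2-(diethoxyphosphoryl)propanoate (racemic) | C=CCC(C)(C)COC(=O)C(C)P(=O)(OCC)OCC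
F6 | step 4 | 2,2-dimethyl-4-oxobutyl 2-(diethoxyphosphoryl)propanoate (racemic) | O=CCC(C)(C)COC(=O)C(C)P(=O)(OCC)OCC
F7 | step 4 | 3-(3-hydroxy-1,4-dioxo-1,4-dihydronaphthalen-2-yl)-2,2-dimethylpropyl 2-(diethoxyphosphoryl)propanoate | CCOP(=O)(OCC)C(C)C(=O)OCC(C)(C)CC1=C(O)C(=O)c2ccccc2C1=O
F8 | step 4 | (2R)-5-(1,3-dioxolan-2-yl)-3-methylidenepentan-2-ol | C[C@@H](O)C(=C)CCC1OCCO1
F9 | step 4 | (6R)-6-methyl-5-methylideneoxan-2-ol (anomer mixture) | C[C@H]1OC(O)CCC1=C
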